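**Plan**

1. Feature: in ring A (a1 C–CH3, a2 CH, a3 C–OH, a4 C–CH2OH, a5 C–OAr, a6 C–CO2) the ether carbon a5 and the carboxyl carbon a6 are adjacent and are tied, through the diaryl ether oxygen and the lactone, to two vicinal oxygens of ring B. An α-carboxy vinylketene plus aryloxyalkyne benzannulation gives exactly this pattern.
2. Cuts: the lactol C–OH stereocentre is set last. Ring A is cut at a3–a4, a5–a6 and a2–a3, together with a1–a6 (made by a 1,2-shift), which also opens the seven-membered lactone. This leads back to a ring B catechol with a diazo keto ester on one oxygen and an alkynyl ether on the other.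
3. Ring B is traced to 2,4,5-trimethoxybenzoic acid by cutting its two side-chain C–C bonds (formyl at C6, hydroxymethyl at C3) and its O-substituents.
4. Forward: ring B is completed (steps 1–8), the alkynyl ether (9–11) and the diazo keto ester (12–16) are attached, ring A and the seven-membered lactone close together (17), and the lactol ring closes on acidic unmasking (18).
5. Stereochemistry: the only stereocentre, the S lactol carbon, comes from an acylative dynamic kinetic resolution (19) and a lipase deacylation that does not touch the C–O bond (20).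

Key step: step 17

Assumption: a 3-hydroxyphthalide lactol epimerises through its ring-opened formyl acid form when base or water above about pH 4 is present; the S lactol is taken to be isolable if the last step and its work-up stay neutral and non-aqueous.

Step 1
Reactants: 1 2,4,5-trimethoxybenzoic acid
Product: 2 rac-3-hydroxy-4,5,7-trimethoxy-2-benzofuran-1(3H)-one (lactol form of 6-formyl-2,4,5-trimethoxybenzoic acid)
Conditions: s-BuLi (2.2 equiv), TMEDA, THF, −78 °C; DMF; aq. HCl
Reagents that add atoms: N,N-dimethylformamide, CN(C)C=O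
Why: Directed ortho-metalation of the lithium carboxylate should occur at C6, the only position ortho to the carboxylate and also flanked by the 5-methoxy group, and formylation gives the formyl acid, which closes to the racemic lactol (this stereocentre disappears in step 2).

Step 2
Reactants: 2 trimethoxy lactol
Product: 3 methyl 2-formyl-3,4,6-trimethoxybenzoate
Conditions: MeI, K2CO3, DMF, 20 °C
Reagents that add atoms: iodomethane, CI
Why: Base opens the lactol to the formyl carboxylate, whose SN2 O-alkylation should give the open-chain methyl ester.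

Step 3
Reactants: 3 trimethoxy formyl ester
Product: 4 methyl 2-formyl-3,4,6-trihydroxybenzoate
Conditions: BBr3 (4.5 equiv), CH2Cl2, −78 → 0 °C; H2O
Reagents that add atoms: none
Why: Lewis acid cleavage of the three aryl methyl ethers, with the methyl ester and the aldehyde expected to survive at or below 0 °C.

Step 4
Reactants: 4 trihydroxy formyl ester
Product: 5 methyl 4-(allyloxy)-2-formyl-3,6-dihydroxybenzoate
Conditions: allyl bromide (1.05 equiv), NaHCO3, DMF, 40 °C
Reagents that add atoms: allyl bromide, C=CCBr
Why: Williamson etherification should select the 4-OH, the only phenol not held in a hydrogen bond to an ortho carbonyl and, being para to the ester, the most acidic unchelated one.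

Step 5
Reactants: 5 allyl ether aldehyde
Product: 6 methyl 4-(allyloxy)-2-(1,3-dioxolan-2-yl)-3,6-dihydroxybenzoate
Conditions: HOCH2CH2OH, p-TsOH (cat.), benzene, reflux (Dean–Stark)
Reagents that add atoms: ethylene glycol, OCCO
Why: Acid-catalysed acetalisation masks the aldehyde, so that the second formyl group can be reduced alone in step 7 and the organolithium step 10 meets no aldehyde.

Step 6
Reactants: 6 dioxolane diphenol
Product: 7 methyl 4-(allyloxy)-2-(1,3-dioxolan-2-yl)-5-formyl-3,6-dihydroxybenzoate
Conditions: MgCl2, Et3N, (CH2O)n, MeCN, reflux, argon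
Reagents that add atoms: formaldehyde (from paraformaldehyde), C=O
Why: Magnesium phenoxide-directed ortho-formylation (Casiraghi–Skattebøl) can only reach C5, the single free ring position, ortho to the 6-OH.

Step 7
Reactants: 7 formyl diphenol
Product: 8 methyl 4-(allyloxy)-2-(1,3-dioxolan-2-yl)-3,6-dihydroxy-5-(hydroxymethyl)benzoate
Conditions: NaBH4, MeOH–THF, 0 °C
Reagents that add atoms: none
Why: Borohydride reduction of the aryl aldehyde, to which the hydrogen-bonded methyl ester and the dioxolane are inert.

Step 8
Reactants: 8 hydroxymethyl diphenol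
Product: 9 methyl 5-(allyloxy)-7-(1,3-dioxolan-2-yl)-6-hydroxy-2,2-dimethyl-4H-1,3-benzodioxine-8-carboxylate
Conditions: 2-methoxypropene, PPTS (cat.), CH2Cl2, 0 °C
Reagents that add atoms: 2-methoxypropene, COC(C)=C
Why: Acid-catalysed ketalisation: the hydroxymethyl group has only one free phenolic neighbour (the other is allylated), so the six-membered acetonide forms there and the phenol next to the dioxolane stays free.

Step 9
Reactants: 9 benzodioxine phenol
Product: 10 methyl 5-(allyloxy)-6-{[(E)-1,2-dichloroethenyl]oxy}-7-(1,3-dioxolan-2-yl)-2,2-dimethyl-4H-1,3-benzodioxine-8-carboxylate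
Conditions: KH, THF, 0 °C; Cl2C=CHCl, 20 °C
Reagents that add atoms: trichloroethylene, ClC=C(Cl)Cl
Why: The potassium phenoxide of the one free phenol adds to dichloroacetylene formed in situ from trichloroethylene (elimination–addition synthesis of 1,2-dichlorovinyl ethers), giving the E ether.

Step 10
Reactants: 10 dichlorovinyl ether
Product: 12 methyl 5-(allyloxy)-7-(1,3-dioxolan-2-yl)-6-[(3-hydroxyprop-1-yn-1-yl)oxy]-2,2-dimethyl-4H-1,3-benzodioxine-8-carboxylate, via lithium aryloxyacetylide 11 (not isolated)
Conditions: n-BuLi (2.2 equiv), THF, −78 °C; (CH2O)n, −78 → 0 °C; H2O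
Reagents that add atoms: formaldehyde (from paraformaldehyde), C=O
Why: Dehydrochlorination and chlorine–lithium exchange convert the dichlorovinyl ether into the lithium acetylide, which adds to formaldehyde; at −78 °C both events should outpace addition to the doubly ortho-substituted methyl ester.

Step 11
Reactants: 12 propargylic alcohol
Product: 13 methyl 5-(allyloxy)-6-[(3-{[tert-butyl(dimethyl)silyl]oxy}prop-1-yn-1-yl)oxy]-7-(1,3-dioxolan-2-yl)-2,2-dimethyl-4H-1,3-benzodioxine-8-carboxylate
Conditions: TBSCl, imidazole, DMF, 0 °C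
Reagents that add atoms: tert-butyldimethylsilyl chloride, CC(C)(C)[Si](C)(C)Cl
Why: Silylation of the primary alcohol under basic conditions, done at once because acid would trigger Meyer–Schuster rearrangement of the alkoxy propargylic alcohol.

Step 12
Reactants: 13 allyl-protected alkynyl ether
Product: 14 methyl 6-[(3-{[tert-butyl(dimethyl)silyl]oxy}prop-1-yn-1-yl)oxy]-7-(1,3-dioxolan-2-yl)-5-hydroxy-2,2-dimethyl-4H-1,3-benzodioxine-8-carboxylate
Conditions: Pd(PPh3)4 (5 mol %), morpholine, THF, 20 °C
Reagents that add atoms: none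
Why: Tsuji–Trost allyl transfer from the aryl allyl ether to morpholine, catalysed by zerovalent palladium, frees the phenol without acid, so the alkynyl ether, silyl ether and acetals should survive; the phenol is used at once.

Step 13
Reactants: 14 phenol
Product: 15 methyl 5-[(bromoacetyl)oxy]-6-[(3-{[tert-butyl(dimethyl)silyl]oxy}prop-1-yn-1-yl)oxy]-7-(1,3-dioxolan-2-yl)-2,2-dimethyl-4H-1,3-benzodioxine-8-carboxylate
Conditions: (BrCH2CO)2O, i-Pr2NEt, DMAP (cat.), CH2Cl2, −20 °C
Reagents that add atoms: bromoacetic anhydride, O=C(CBr)OC(=O)CBr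
Why: DMAP-catalysed O-acylation of the phenol under basic conditions, with no free acid or acyl halide that could add to the alkynyl ether.

Step 14
Reactants: 15 bromoacetate
Product: 16 methyl 5-[(diazoacetyl)oxy]-6-[(3-{[tert-butyl(dimethyl)silyl]oxy}prop-1-yn-1-yl)oxy]-7-(1,3-dioxolan-2-yl)-2,2-dimethyl-4H-1,3-benzodioxine-8-carboxylate
Conditions: TsNHNHTs, DBU, THF, 0 °C
Reagents that add atoms: N,N'-ditosylhydrazine, Cc1ccc(cc1)S(=O)(=O)NNS(=O)(=O)c1ccc(C)cc1
Why: N-Alkylation of ditosylhydrazine by the bromoacetate and twofold base-induced loss of sulfinate give the diazoacetate (diazoacetate synthesis from bromoacetates).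

Step 15
Reactants: 16 aryl diazoacetate
Product: 17 methyl 5-[(2-diazo-3-hydroxy-4-methylpent-4-enoyl)oxy]-6-[(3-{[tert-butyl(dimethyl)silyl]oxy}prop-1-yn-1-yl)oxy]-7-(1,3-dioxolan-2-yl)-2,2-dimethyl-4H-1,3-benzodioxine-8-carboxylate (racemic carbinol)
Conditions: methacrolein, DBU (20 mol %), MeCN, 0 → 20 °C
Reagents that add atoms: methacrolein, CC(=C)C=O
Why: Base-catalysed aldol-type 1,2-addition of the diazoacetate carbanion to the enal; the new carbinol centre is racemic and is oxidised away in step 16.

Step 16
Reactants: 17 diazo hydroxy ester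
Product: 18 methyl 5-[(2-diazo-4-methyl-3-oxopent-4-enoyl)oxy]-6-[(3-{[tert-butyl(dimethyl)silyl]oxy}prop-1-yn-1-yl)oxy]-7-(1,3-dioxolan-2-yl)-2,2-dimethyl-4H-1,3-benzodioxine-8-carboxylate
Conditions: Dess–Martin periodinane, pyridine, CH2Cl2, 0 °C
Reagents that add atoms: none
Why: Buffered Dess–Martin oxidation of an α-diazo-β-hydroxy ester to the α-diazo-β-keto ester, which should leave the diazo group and the alkynyl ether intact.

Step 17
Reactants: 18 diazo keto ester
Product: 23 protected depsidone (ring A phenol free; CH2OTBS; ring B acetonide/methyl ester/1,3-dioxolane), via vinylketene 19 (not isolated), via cyclobutenone 20 (not isolated), via dienylketene 21 (not isolated), via cyclohexadienone 22 (not isolated)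
Conditions: hν (300 nm, Pyrex), degassed PhMe (0.002 M), 20 °C; then 80 °C
Reagents that add atoms: none
Why: Proposed new method: irradiation expels N2 from 18 and the isopropenyl group shifts to the diazo carbon (Wolff rearrangement, making a1–a6) to give vinylketene 19 with the aryl ester on its α-carbon; 19 adds [2+2] across the tethered aryloxyalkyne to cyclobutenone 20, and warming opens 20 (4π) to dienylketene 21, which closes (6π) to cyclohexadienone 22 and tautomerises to phenol 23. The closest known reaction type is the Danheiser benzannulation of photochemically generated vinylketenes with alkoxy- and siloxyalkynes, known between separate partners and from diazo ketones, so both the diazo β-keto ester and the catechol tether are untested. The seven-membered lactone closes in the [2+2] event, when the ketene α-carbon bonds to the oxygen-bearing alkyne carbon (a5–a6) while the ketene carbonyl carbon bonds to the other alkyne carbon (a3–a4); ring A closes by disrotatory 6π electrocyclisation of 21 between the ketene carbon and the isopropenyl CH2 (a2–a3), the cis arrangement being fixed because the central double bond of 21 is endocyclic in the seven-membered ring. No stereocentre survives, the quaternary carbon of 20 being lost on ring opening. The step needs one [2+2] regiochemistry and intramolecular ketene capture: the former is secured jointly by the tether (the reverse orientation would need an eight-membered ring) and by the matched polarity of the electrophilic ketene carbonyl carbon and the nucleophilic β-carbon of the alkynyl ether, the latter by high dilution.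

Step 18
Reactants: 23 protected depsidone
Product: 24 rac-1,4,10-trihydroxy-5,11-bis(hydroxymethyl)-8-methyl-1H-isobenzofuro[4,5-b][1,4]benzodioxepine-3,7-dione (racemic lactol)
Conditions: 1 M H2SO4 (aq)–THF (1:3), 20 → 40 °C
Reagents that add atoms: water, O
Why: Acid hydrolysis removes the silyl ether, acetonide and dioxolane, and the freed aldehyde, as its hydrate, attacks the neighbouring methyl ester (anchimerically assisted ester cleavage) with loss of methanol to give the hydroxyphthalide lactol as a racemate.

Step 19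
Reactants: 24 racemic lactol
Product: 25 (1S)-pentapropanoate of the target (both phenols; both CH2OH groups; lactol OH esterified)
Conditions: benzotetramisole [2-phenyl-2,3-dihydroimidazo[2,1-b][1,3]benzothiazole] (10 mol %, as the single enantiomer that leads to the 1S ester), (EtCO)2O (8 equiv), i-Pr2NEt, THF, 0 °C
Reagents that add atoms: propionic anhydride, CCC(=O)OC(=O)CC
Why: Isothiourea-catalysed acylative dynamic kinetic resolution: under i-Pr2NEt the lactol enantiomers interconvert through the ring-opened formyl carboxylate while the chiral acyl isothiouronium esterifies one of them faster, with the catalyst enantiomer chosen so that this is the S lactol (to be verified), and the four other hydroxyls are esterified without stereochemical consequence.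

Step 20
Reactants: 25 (1S)-pentapropanoate
Product: 26 (1S)-1,4,10-trihydroxy-5,11-bis(hydroxymethyl)-8-methyl-1H-isobenzofuro[4,5-b][1,4]benzodioxepine-3,7-dione (target CNP0155661.1)
Conditions: immobilised Candida antarctica lipase B, n-BuOH, MTBE–THF, 30 °C; filtration and evaporation without aqueous or basic work-up
Reagents that add atoms: none
Why: Lipase-catalysed alcoholysis cleaves all five esters by acyl–oxygen fission under neutral, non-aqueous conditions, so the C–O bond at the lactol carbon is never broken and the S configuration from step 19 should be retained.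

**Compound list**

1 | 2,4,5-trimethoxybenzoic acid | COc1cc(OC)c(C(=O)O)cc1OC | starting material
2 | rac-3-hydroxy-4,5,7-trimethoxy-2-benzofuran-1(3H)-one | COc1cc(OC)c2c(c1OC)C(O)OC2=O | intermediate
3 | methyl 2-formyl-3,4,6-trimethoxybenzoate | COC(=O)c1c(OC)cc(OC)c(OC)c1C=O | intermediate
4 | methyl 2-formyl-3,4,6-trihydroxybenzoate | COC(=O)c1c(O)cc(O)c(O)c1C=O | intermediate
5 | methyl 4-(allyloxy)-2-formyl-3,6-dihydroxybenzoate | COC(=O)c1c(O)cc(OCC=C)c(O)c1C=O | intermediate
6 | methyl 4-(allyloxy)-2-(1,3-dioxolan-2-yl)-3,6-dihydroxybenzoate | COC(=O)c1c(O)cc(OCC=C)c(O)c1C1OCCO1 | intermediate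
7 | methyl 4-(allyloxy)-2-(1,3-dioxolan-2-yl)-5-formyl-3,6-dihydroxybenzoate | COC(=O)c1c(O)c(C=O)c(OCC=C)c(O)c1C1OCCO1 | intermediate
8 | methyl 4-(allyloxy)-2-(1,3-dioxolan-2-yl)-3,6-dihydroxy-5-(hydroxymethyl)benzoate | COC(=O)c1c(O)c(CO)c(OCC=C)c(O)c1C1OCCO1 | intermediate
9 | methyl 5-(allyloxy)-7-(1,3-dioxolan-2-yl)-6-hydroxy-2,2-dimethyl-4H-1,3-benzodioxine-8-carboxylate | COC(=O)c1c2OC(C)(C)OCc2c(OCC=C)c(O)c1C1OCCO1 | intermediate
10 | methyl 5-(allyloxy)-6-{[(E)-1,2-dichloroethenyl]oxy}-7-(1,3-dioxolan-2-yl)-2,2-dimethyl-4H-1,3-benzodioxine-8-carboxylate | COC(=O)c1c2OC(C)(C)OCc2c(OCC=C)c(O/C(Cl)=C\Cl)c1C1OCCO1 | intermediate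
11 | lithium aryloxyacetylide: methyl 5-(allyloxy)-7-(1,3-dioxolan-2-yl)-6-[(lithioethynyl)oxy]-2,2-dimethyl-4H-1,3-benzodioxine-8-carboxylate | COC(=O)c1c2OC(C)(C)OCc2c(OCC=C)c(OC#C[Li])c1C1OCCO1 | intermediate
12 | methyl 5-(allyloxy)-7-(1,3-dioxolan-2-yl)-6-[(3-hydroxyprop-1-yn-1-yl)oxy]-2,2-dimethyl-4H-1,3-benzodioxine-8-carboxylate | COC(=O)c1c2OC(C)(C)OCc2c(OCC=C)c(OC#CCO)c1C1OCCO1 | intermediate
13 | methyl 5-(allyloxy)-6-[(3-{[tert-butyl(dimethyl)silyl]oxy}prop-1-yn-1-yl)oxy]-7-(1,3-dioxolan-2-yl)-2,2-dimethyl-4H-1,3-benzodioxine-8-carboxylate | COC(=O)c1c2OC(C)(C)OCc2c(OCC=C)c(OC#CCO[Si](C)(C)C(C)(C)C)c1C1OCCO1 | intermediate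
14 | methyl 6-[(3-{[tert-butyl(dimethyl)silyl]oxy}prop-1-yn-1-yl)oxy]-7-(1,3-dioxolan-2-yl)-5-hydroxy-2,2-dimethyl-4H-1,3-benzodioxine-8-carboxylate | COC(=O)c1c2OC(C)(C)OCc2c(O)c(OC#CCO[Si](C)(C)C(C)(C)C)c1C1OCCO1 | intermediate
15 | 5-(bromoacetoxy) derivative of 14 | COC(=O)c1c2OC(C)(C)OCc2c(OC(=O)CBr)c(OC#CCO[Si](C)(C)C(C)(C)C)c1C1OCCO1 | intermediate
16 | 5-(diazoacetoxy) derivative of 14 | COC(=O)c1c2OC(C)(C)OCc2c(OC(=O)C=[N+]=[N-])c(OC#CCO[Si](C)(C)C(C)(C)C)c1C1OCCO1 | intermediate
17 | 5-[(2-diazo-3-hydroxy-4-methylpent-4-enoyl)oxy] derivative of 14, racemic carbinol | COC(=O)c1c2OC(C)(C)OCc2c(OC(=O)C(=[N+]=[N-])C(O)C(C)=C)c(OC#CCO[Si](C)(C)C(C)(C)C)c1C1OCCO1 | intermediate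
18 | 5-[(2-diazo-4-methyl-3-oxopent-4-enoyl)oxy] derivative of 14 (precursor of the key step) | C=C(C)C(=O)C(=[N+]=[N-])C(=O)Oc1c2COC(C)(C)Oc2c(C(=O)OC)c(C2OCCO2)c1OC#CCO[Si](C)(C)C(C)(C)C | intermediate
19 | vinylketene: aryl 3-methyl-2-(oxomethylidene)but-3-enoate on the ring B oxygen | C=C(C)C(=C=O)C(=O)Oc1c2COC(C)(C)Oc2c(C(=O)OC)c(C2OCCO2)c1OC#CCO[Si](C)(C)C(C)(C)C | intermediate
20 | cyclobutenone fused to the seven-membered lactone (racemic quaternary carbon bearing isopropenyl) | O=C1C(CO[Si](C)(C)C(C)(C)C)=C2Oc3c(OC(=O)C12C(C)=C)c4COC(C)(C)Oc4c(C(=O)OC)c3C3OCCO3 | intermediate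
21 | dienylketene with the central double bond inside the seven-membered lactone | O=C=C(CO[Si](C)(C)C(C)(C)C)C1=C(C(C)=C)C(=O)Oc2c(O1)c(C3OCCO3)c(C(=O)OC)c3OC(C)(C)OCc23 | intermediate
22 | cyclohexa-2,4-dienone tautomer of 23 | O=C1CC(C)=C2C(=O)Oc3c(OC2=C1CO[Si](C)(C)C(C)(C)C)c(C4OCCO4)c(C(=O)OC)c4OC(C)(C)OCc34 | intermediate
23 | protected depsidone: ring A phenol free, CH2OTBS; ring B acetonide, methyl ester, 1,3-dioxolane | Cc1cc(O)c(CO[Si](C)(C)C(C)(C)C)c2c1C(=O)Oc1c3COC(C)(C)Oc3c(C(=O)OC)c(C3OCCO3)c1O2 | intermediate
24 | rac-1,4,10-trihydroxy-5,11-bis(hydroxymethyl)-8-methyl-1H-isobenzofuro[4,5-b][1,4]benzodioxepine-3,7-dione | Cc1cc(O)c(CO)c2c1C(=O)Oc1c(CO)c(O)c3c(c1O2)C(O)OC3=O | intermediate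
25 | (1S)-pentapropanoate of the target | Cc1cc(OC(=O)CC)c(COC(=O)CC)c2c1C(=O)Oc1c(COC(=O)CC)c(OC(=O)CC)c3c(c1O2)[C@@H](OC(=O)CC)OC3=O | intermediate
26 | (1S)-1,4,10-trihydroxy-5,11-bis(hydroxymethyl)-8-methyl-1H-isobenzofuro[4,5-b][1,4]benzodioxepine-3,7-dione | Cc1cc(O)c(CO)c2c1C(=O)Oc1c(CO)c(O)c3c(c1O2)[C@@H](O)OC3=O | target

**Count**

Total: 20 steps. Longest linear sequence: 20 steps (1 to 26); all other inputs are commercial reagents.

**Steps most likely to fail**

Step 17. The excited diazo keto ester may lose nitrogen without the 1,2-shift and react as a carbene at the alkynyl ether or the alkene. The ester-substituted ketene may be captured through its ester carbonyl in a [4+2] sense instead of [2+2], or by a second molecule. The fallback makes the ring A construction intermolecular and thermal, which is established benzannulation chemistry, and closes the lactone afterwards. It sets out from 13. Heating 13 with the known 3-methylcyclobut-2-en-1-one (toluene, 80–110 °C) would give the diaryl ether phenol F1, by electrocyclic opening to (isopropenyl)ketene, [2+2] addition to the alkynyl ether and the usual 4π/6π cascade. Bromination with NBS (MeCN, −20 °C) para to the new phenol, between the methyl group and the ether oxygen, would give the aryl bromide F2. Deallylation as in step 12 would give the bromo diphenol F3. Carbonylative lactonisation (Pd(OAc)2, Xantphos, CO at 1 atm, Et3N, toluene, 80 °C) would then close the seven-membered lactone and return to the route at 23.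

Step 10. Addition of butyllithium to the methyl ester, or attack on the allyl ether, may compete with elimination and chlorine–lithium exchange. The fallback avoids organolithium reagents and sets out from 9. The dibromoalkene F4 would be made from commercial (tert-butyldimethylsilyloxy)acetaldehyde by CBr4/PPh3 olefination (Ramirez/Corey–Fuchs). Copper-catalysed coupling of phenol 9 with F4 (CuI, 2,2'-bipyridine, K3PO4, toluene, 110 °C) would give the Z bromo enol ether F5. Anti elimination of HBr with KOtBu (THF, 0 °C) would give the silylated alkynyl ether and return to the route at 13, replacing steps 9 to 11.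

Step 19. Enantioselection may be eroded by an uncatalysed acylation channel through the mixed anhydride of the ring-opened formyl carboxylate. The fallback replaces asymmetric catalysis by resolution and sets out from 24. Exhaustive propionylation with propionic anhydride, pyridine and DMAP would give the racemic pentapropanoate F6. Preparative chromatography on a chiral stationary phase would separate it into 25 and the R pentapropanoate F7, which is set aside. The route is rejoined at 25.

Further compounds
F1 | step 17 | methyl 5-(allyloxy)-6-[2-({[tert-butyl(dimethyl)silyl]oxy}methyl)-3-hydroxy-5-methylphenoxy]-7-(1,3-dioxolan-2-yl)-2,2-dimethyl-4H-1,3-benzodioxine-8-carboxylate | Cc1cc(O)c(CO[Si](C)(C)C(C)(C)C)c(Oc2c(OCC=C)c3COC(C)(C)Oc3c(C(=O)OC)c2C2OCCO2)c1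
F2 | step 17 | 6-bromo derivative of F1 on the phenoxy ring (bromine para to the phenol) | Cc1cc(O)c(CO[Si](C)(C)C(C)(C)C)c(Oc2c(OCC=C)c3COC(C)(C)Oc3c(C(=O)OC)c2C2OCCO2)c1Br
F3 | step 17 | deallylated F2 (5-hydroxy benzodioxine) | Cc1cc(O)c(CO[Si](C)(C)C(C)(C)C)c(Oc2c(O)c3COC(C)(C)Oc3c(C(=O)OC)c2C2OCCO2)c1Br
F4 | step 10 | tert-butyl[(3,3-dibromoprop-2-en-1-yl)oxy]dimethylsilane | BrC(Br)=CCO[Si](C)(C)C(C)(C)C
F5 | step 10 | methyl 5-(allyloxy)-6-{[(1Z)-1-bromo-3-{[tert-butyl(dimethyl)silyl]oxy}prop-1-en-1-yl]oxy}-7-(1,3-dioxolan-2-yl)-2,2-dimethyl-4H-1,3-benzodioxine-8-carboxylate | COC(=O)c1c2OC(C)(C)OCc2c(OCC=C)c(O/C(Br)=C/CO[Si](C)(C)C(C)(C)C)c1C1OCCO1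
F6 | step 19 | racemic pentapropanoate of the target | Cc1cc(OC(=O)CC)c(COC(=O)CC)c2c1C(=O)Oc1c(COC(=O)CC)c(OC(=O)CC)c3c(c1O2)C(OC(=O)CC)OC3=O
F7 | step 19 | (1R)-pentapropanoate of the target | Cc1cc(OC(=O)CC)c(COC(=O)CC)c2c1C(=O)Oc1c(COC(=O)CC)c(OC(=O)CC)c3c(c1O2)[C@H](OC(=O)CC)OC3=O
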